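(The runs are calculated with constants of no real substance; the scatter is artificial.)

Late readings were what I needed first, since the flask is wanted out to 15 min and the earlier runs stop at 12.0 min.

| flask | left-handed substrate | right-handed substrate | reagent | free catalyst | racemization catalyst | remark | time |
|---|---|---|---|---|---|---|---|
| ochre | 0.013 M | 0.013 M | 0.044 M | 1 mM | 0.14 mM | run made earlier |  |
| violet | 0.030 M | 0.030 M | 0.044 M | 1 mM | 0.14 mM | run made earlier |  |
| amber | 0.020 M | 0.020 M | 0.044 M | 1 mM | 0.28 mM | run made earlier |  |
| flask | 0.020 M | 0.020 M | 0.0440 M | 1.0 mM | 0.14 mM |  | 15 min |

- ochre (time / min: left-handed product / %, left-handed substrate / %): 1.00: 10, 37; 3.00: 26, 30; 6.00: 38, 18; 8.00: 47, 12; 12.0: 52, 6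
- violet (time / min: left-handed product / %, left-handed substrate / %): 1.00: 11, 39; 2.00: 18, 34; 3.00: 21, 29; 6.00: 33, 20; 12.0: 43, 18
- amber (time / min: left-handed product / %, left-handed substrate / %): 2.50: 25, 32; 5.00: 35, 24; 8.00: 42, 15; 10.0: 49, 16; 12.0: 51, 15

(readings scatter by 1.5 percentage points)

- free catalyst is single-handed; left-handed substrate and right-handed substrate are mirror images of each other, charged as a racemate, each of them at the stated concentration
- what may be going on: left-handed substrate + racemization catalyst <-> right-handed substrate + racemization catalyst; racemization catalyst <-> dormant form; reagent + free catalyst + left-handed substrate -> free catalyst + left-handed product; reagent + free catalyst + right-handed substrate -> free catalyst + right-handed product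

1. amount of left-handed product in percent of the left-handed substrate and right-handed substrate together charged, at 3.0 min, 8.0 min and 15 min

Before taking any number, I asked in logarithms which givens had to be known well. The reagent and free catalyst stood at 0.0440 M and 1.0 mM in the flask and in each run, so the flask asked nothing new of them. The charge did change: from ochre to violet it rose by a factor 2.31, while the left-handed product at 12.0 min fell from 52% to 43%. From these two scattered readings I read n = −0.227, my loading exponent, the logarithmic sensitivity of the left-handed product to the charge at a fixed time. For going from ochre to the flask's charge I therefore reckoned a factor of 0.907 on the left-handed product, an estimated cost of 4.8 percentage points at 12.0 min.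

Carried to amber, which has the flask's charge, n turned the ochre reading into 47.2%, but amber read 51% with twice the racemization catalyst. That reads as an exponent of 0.113, about half the size of n, and the flask shares ochre's 0.14 mM anyway. So I multiplied ochre's readings by the factor, getting 23.6% at 3.0 min and 42.6% at 8.0 min, and continued the last slope to 50.6% at 15 min.

The forecast gave 24%, 40% and 51%, saying “I interpolate their smoothed curves”; my figure at 8.0 min stood 2.6 points above it.

The flask gave 26.3%, 43.1% and 52.7%, so the forecast was right within the tolerance.

    left-handed substrate + racemization catalyst ⇌ right-handed substrate + racemization catalyst, rate k1*[racemization catalyst]*[left-handed substrate] forward; the back reaction follows from the equilibrium constant (k = 46.0 /M/s)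
    racemization catalyst ⇌ dormant form (K = 3.80, k = 0.00280 /s)
    reagent + free catalyst + left-handed substrate → free catalyst + left-handed product (k = 110 /M²/s)
    reagent + free catalyst + right-handed substrate → free catalyst + right-handed product (k = 41.0 /M²/s)

At 15.0 min the flask held 24.1% of its racemization catalyst in the active form and 75.9% as dormant form. Used once more, n took the flask's 26.3% at 3.0 min to 24.0% for violet's charge, where violet read 21%.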